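**Strategy.** The flavone is cut through ring A, leaving rings C and B intact. The step exploits the alternating oxygen pattern of ring A. The oxygen at C5 is read as a ketene carbonyl, the methoxy carbon C7 as the oxygenated carbon of methoxyacetylene, and O1 at C8a as the ring oxygen of a 4-pyranone. In one operation a photochemical Wolff rearrangement, a [2+2] cycloaddition, a four-electron ring opening and a six-electron ring closure forge C5–C6, C7–C8 and C4a–C5 and deliver the 5-hydroxy-7-methoxychromone. The precursor is a 2-aryl-3-methoxy-4-pyranone with a diazoacetyl group at C6, a free CH at C5 and both ring B phenols masked as benzyl ethers.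

Key step: step 10

Remark: the target has no stereocentre, so no configuration has to be set; methoxyacetylene boils near room temperature and is assumed to be made fresh and dosed as a cold stock solution.

Step 1
Reactants: 1 methoxyhydroquinone (2-methoxybenzene-1,4-diol)
Product: 2 1,4-bis(benzyloxy)-2-methoxybenzene
Conditions: BnBr, K2CO3, DMF, N2, 60 °C
Reagents that add atoms: benzyl bromide, BrCc1ccccc1
Why: Williamson ether synthesis, in which both phenoxides are alkylated by the benzylic bromide and exclusion of air keeps the hydroquinone from oxidising to the quinone.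

Step 2
Reactants: 2 1,4-bis(benzyloxy)-2-methoxybenzene
Product: 3 1,4-bis(benzyloxy)-2-bromo-5-methoxybenzene
Conditions: NBS, MeCN, 0 °C, dark
Reagents that add atoms: N-bromosuccinimide, O=C1CCC(=O)N1Br
Why: Electrophilic aromatic bromination, directed to the carbon para to OMe and ortho to one OBn, the only position activated by two oxygen donors that does not lie between two substituents, as in other 1,2,4-trialkoxybenzenes.

Step 3
Reactants: 3 1,4-bis(benzyloxy)-2-bromo-5-methoxybenzene
Product: 4 2-[2,5-bis(benzyloxy)-4-methoxyphenyl]-4,4,5,5-tetramethyl-1,3,2-dioxaborolane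
Conditions: B2pin2, PdCl2(dppf) (cat.), KOAc, 1,4-dioxane, 90 °C
Reagents that add atoms: bis(pinacolato)diboron, CC1(C)OB(OC1(C)C)B1OC(C)(C)C(C)(C)O1
Why: Miyaura borylation, in which oxidative addition of the aryl bromide to zerovalent palladium, acetate-assisted transmetalation from B2pin2 and reductive elimination should give the pinacol boronate, which resists protodeboronation better than the free electron-rich boronic acid.

Step 4
Reactants: 5 kojic acid
Product: 6 6-bromokojic acid (2-bromo-3-hydroxy-6-(hydroxymethyl)-4H-pyran-4-one)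
Conditions: NBS, MeCN, 0 °C to rt, dark
Reagents that add atoms: N-bromosuccinimide, O=C1CCC(=O)N1Br
Why: Electrophilic bromination of an enol that behaves like a phenol, at C6 ortho to the hydroxyl, the carbon at which kojic acid also undergoes Mannich, aldol and azo-coupling reactions, while C3 is not activated.

Step 5
Reactants: 6 6-bromokojic acid
Product: 7 2-bromo-6-(hydroxymethyl)-3-methoxy-4H-pyran-4-one
Conditions: MeI, K2CO3, DMF, rt
Reagents that add atoms: iodomethane, CI
Why: Williamson O-methylation, selective because carbonate deprotonates only the acidic enolic hydroxyl and leaves the primary alcohol un-ionised and unalkylated.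

Step 6
Reactants: 7 2-bromo-6-(hydroxymethyl)-3-methoxy-4H-pyran-4-one; 4 ring B pinacol boronate
Product: 8 2-[2,5-bis(benzyloxy)-4-methoxyphenyl]-6-(hydroxymethyl)-3-methoxy-4H-pyran-4-one
Conditions: Pd(OAc)2 (cat.), SPhos, K3PO4, 1,4-dioxane–H2O, 70 °C
Reagents that add atoms: none
Why: Suzuki–Miyaura coupling, in which the C–Br bond of 7 is a vinylogous acyl bromide that adds readily to zerovalent palladium, the bulky electron-rich phosphine speeds transmetalation and reductive elimination at the ortho-substituted biaryl bond, and the free alcohol is a spectator.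

Step 7
Reactants: 8 2-[2,5-bis(benzyloxy)-4-methoxyphenyl]-6-(hydroxymethyl)-3-methoxy-4H-pyran-4-one
Product: 10 6-[2,5-bis(benzyloxy)-4-methoxyphenyl]-5-methoxy-4-oxo-4H-pyran-2-carboxylic acid, via pyranone aldehyde 9 (not isolated)
Conditions: TEMPO (cat.), PhI(OAc)2, CH2Cl2–H2O, rt
Reagents that add atoms: water, O
Why: TEMPO/PhI(OAc)2 oxidation of a primary alcohol, in which the oxoammonium ion takes 8 to aldehyde 9, whose hydrate forms easily next to the electron-poor pyranone and is oxidised on to the acid, while the chlorine-free terminal oxidant leaves the electron-rich ring B and the aryl benzyl ethers alone.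

Step 8
Reactants: 10 6-[2,5-bis(benzyloxy)-4-methoxyphenyl]-5-methoxy-4-oxo-4H-pyran-2-carboxylic acid
Product: 12 2-[2,5-bis(benzyloxy)-4-methoxyphenyl]-6-(diazoacetyl)-3-methoxy-4H-pyran-4-one, via acid chloride 11 (not isolated)
Conditions: (COCl)2, DMF (cat.), CH2Cl2, 0 °C to rt, evaporate; CH2N2 (excess), Et2O–THF, −10 to 0 °C, excess purged with N2
Reagents that add atoms: oxalyl chloride, O=C(Cl)C(=O)Cl (chlorine of 11 only); diazomethane, C=[N+]=[N-]
Why: Acylation of diazomethane, the first stage of the Arndt–Eistert sequence, in which the acid chloride has no alpha hydrogen and acylates diazomethane within minutes at low temperature, far faster than a dipolar addition to the donor-substituted pyranone C=C bond, while the excess diazomethane scavenges HCl.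

Step 9
Reactants: 13 chloroacetaldehyde dimethyl acetal
Product: 16 methoxyacetylene, via 2-chlorovinyl methyl ether 14 (not isolated), via sodium methoxyacetylide 15 (not isolated)
Conditions: NaNH2 (3 equiv), liq. NH3, −33 °C; NH3 evaporated; cold brine; distilled into cold ClCH2CH2Cl
Reagents that add atoms: none
Why: Two successive base-induced eliminations (methanol, then HCl from 14), the standard 1-alkoxyalkyne synthesis from haloacetals, with a third equivalent of amide that stores the product as the non-volatile acetylide 15 until the cold aqueous quench.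

Step 10
Reactants: 12 2-[2,5-bis(benzyloxy)-4-methoxyphenyl]-6-(diazoacetyl)-3-methoxy-4H-pyran-4-one; 16 methoxyacetylene
Product: 21 2-[2,5-bis(benzyloxy)-4-methoxyphenyl]-5-hydroxy-3,7-dimethoxy-4H-chromen-4-one, via pyranonylketene 17 (not isolated), via cyclobutenone 18 (not isolated), via dienylketene 19 (not isolated), via keto tautomer 20 (not isolated)
Conditions: hν (LED, ca. 440 nm), 16 (excess), degassed ClCH2CH2Cl, Pyrex, 5 °C; excess 16 vented; 85 °C, dark
Reagents that add atoms: none
Why: Blue light expels N2 from 12 with a 1,2-shift of the pyranonyl group (photochemical Wolff rearrangement) to give ketene 17, whose carbonyl carbon is attacked by the unsubstituted, nucleophilic carbon of ynol ether 16, so that a [2+2] cycloaddition forms C5–C6 and C7–C8 in cyclobutenone 18. Heating cleaves the C5–C8 bond of 18 in a reversible conrotatory four-electron opening, and the equilibrium drains through dienylketene 19, the isomer that holds the ketene arm and the pyranonyl group cis. Ring A, the only ring closed, forms by disrotatory six-electron electrocyclisation of 19, which joins the ketene carbon to the pyranone CH (C4a–C5), and enolisation of keto tautomer 20 gives the hydrogen-bonded phenol 21. The closest known reaction type is the Danheiser benzannulation in its diazoketone form, established for alkenyl, aryl and heteroaryl diazomethyl ketones with alkoxy- and siloxyalkynes, and the weakly aromatic pyranone C5=C6 bond should behave like the alkenyl cases. The substrates themselves meet both regiochemical demands: the polarity of 16 places OMe on C7, meta to the new hydroxyl, and closure has a single site because the other neighbour of C8a is the ring oxygen. No stereocentre is left (the sp3 carbons of 18 and 20 are racemic and transient), and light of about 440 nm reaches only the weak visible band of the yellow diazoketone, so the pyranone and 3-methoxyflavone chromophores, which are photolabile in the ultraviolet, stay unexcited.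

Step 11
Reactants: 21 2-[2,5-bis(benzyloxy)-4-methoxyphenyl]-5-hydroxy-3,7-dimethoxy-4H-chromen-4-one
Product: 22 2-[2,5-bis(benzyloxy)-4-methoxyphenyl]-3,5,7-trimethoxy-4H-chromen-4-one
Conditions: Me2SO4, K2CO3, acetone, reflux
Reagents that add atoms: dimethyl sulfate, COS(=O)(=O)OC
Why: Williamson O-methylation, in which carbonate in refluxing acetone deprotonates even the hydrogen-bonded 5-hydroxyl, the standard way to permethylate 5-hydroxyflavones, and no other acidic site is present.

Step 12
Reactants: 22 2-[2,5-bis(benzyloxy)-4-methoxyphenyl]-3,5,7-trimethoxy-4H-chromen-4-one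
Product: 23 5-O-methyloxyayanin-A (2-(2,5-dihydroxy-4-methoxyphenyl)-3,5,7-trimethoxy-4H-chromen-4-one)
Conditions: H2 (1 atm), Pd/C, EtOAc–MeOH, rt; filtration under Ar
Reagents that add atoms: none
Why: Catalytic hydrogenolysis of aryl benzyl ethers, which cleaves both O–CH2Ph bonds under one atmosphere of hydrogen without reducing the tetrasubstituted C2=C3 bond or the carbonyl of a 3-methoxyflavone, with air kept out in the work-up because ring B is now a hydroquinone.

**Compound list**

1 | methoxyhydroquinone (2-methoxybenzene-1,4-diol) | COc1cc(O)ccc1O | starting material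
2 | 1,4-bis(benzyloxy)-2-methoxybenzene | COc1cc(OCc2ccccc2)ccc1OCc1ccccc1 | intermediate
3 | 1,4-bis(benzyloxy)-2-bromo-5-methoxybenzene | Brc1cc(OCc2ccccc2)c(OC)cc1OCc1ccccc1 | intermediate
4 | 2-[2,5-bis(benzyloxy)-4-methoxyphenyl]-4,4,5,5-tetramethyl-1,3,2-dioxaborolane | CC1(C)OB(OC1(C)C)c1cc(OCc2ccccc2)c(OC)cc1OCc1ccccc1 | intermediate
5 | kojic acid (5-hydroxy-2-(hydroxymethyl)-4H-pyran-4-one) | O=c1cc(CO)occ1O | starting material
6 | 6-bromokojic acid (2-bromo-3-hydroxy-6-(hydroxymethyl)-4H-pyran-4-one) | O=c1cc(CO)oc(Br)c1O | intermediate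
7 | 2-bromo-6-(hydroxymethyl)-3-methoxy-4H-pyran-4-one | COc1c(Br)oc(CO)cc1=O | intermediate
8 | 2-[2,5-bis(benzyloxy)-4-methoxyphenyl]-6-(hydroxymethyl)-3-methoxy-4H-pyran-4-one | OCc1cc(=O)c(OC)c(-c2cc(OCc3ccccc3)c(OC)cc2OCc2ccccc2)o1 | intermediate
9 | 6-[2,5-bis(benzyloxy)-4-methoxyphenyl]-5-methoxy-4-oxo-4H-pyran-2-carbaldehyde | O=Cc1cc(=O)c(OC)c(-c2cc(OCc3ccccc3)c(OC)cc2OCc2ccccc2)o1 | intermediate
10 | 6-[2,5-bis(benzyloxy)-4-methoxyphenyl]-5-methoxy-4-oxo-4H-pyran-2-carboxylic acid | OC(=O)c1cc(=O)c(OC)c(-c2cc(OCc3ccccc3)c(OC)cc2OCc2ccccc2)o1 | intermediate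
11 | 6-[2,5-bis(benzyloxy)-4-methoxyphenyl]-5-methoxy-4-oxo-4H-pyran-2-carbonyl chloride | ClC(=O)c1cc(=O)c(OC)c(-c2cc(OCc3ccccc3)c(OC)cc2OCc2ccccc2)o1 | intermediate
12 | 2-[2,5-bis(benzyloxy)-4-methoxyphenyl]-6-(diazoacetyl)-3-methoxy-4H-pyran-4-one | [N-]=[N+]=CC(=O)c1cc(=O)c(OC)c(-c2cc(OCc3ccccc3)c(OC)cc2OCc2ccccc2)o1 | intermediate
13 | chloroacetaldehyde dimethyl acetal (2-chloro-1,1-dimethoxyethane) | COC(CCl)OC | starting material
14 | 2-chlorovinyl methyl ether (1-chloro-2-methoxyethene, E/Z mixture) | COC=CCl | intermediate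
15 | sodium methoxyacetylide | COC#[C-].[Na+] | intermediate
16 | methoxyacetylene (methoxyethyne) | COC#C | intermediate
17 | {6-[2,5-bis(benzyloxy)-4-methoxyphenyl]-5-methoxy-4-oxo-4H-pyran-2-yl}ketene | O=C=Cc1cc(=O)c(OC)c(-c2cc(OCc3ccccc3)c(OC)cc2OCc2ccccc2)o1 | intermediate
18 | 4-{6-[2,5-bis(benzyloxy)-4-methoxyphenyl]-5-methoxy-4-oxo-4H-pyran-2-yl}-3-methoxycyclobut-2-en-1-one (racemic) | COC1=CC(=O)C1c1cc(=O)c(OC)c(-c2cc(OCc3ccccc3)c(OC)cc2OCc2ccccc2)o1 | intermediate
19 | 4-{6-[2,5-bis(benzyloxy)-4-methoxyphenyl]-5-methoxy-4-oxo-4H-pyran-2-yl}-3-methoxybuta-1,3-dien-1-one, ketene arm and pyranonyl group cis on C3=C4 | O=C=C/C(OC)=C\c1cc(=O)c(OC)c(-c2cc(OCc3ccccc3)c(OC)cc2OCc2ccccc2)o1 | intermediate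
20 | 2-[2,5-bis(benzyloxy)-4-methoxyphenyl]-3,7-dimethoxy-4aH-chromene-4,5-dione (racemic keto tautomer of 21) | COC1=CC(=O)C2C(=O)C(OC)=C(c3cc(OCc4ccccc4)c(OC)cc3OCc3ccccc3)OC2=C1 | intermediate
21 | 2-[2,5-bis(benzyloxy)-4-methoxyphenyl]-5-hydroxy-3,7-dimethoxy-4H-chromen-4-one | COc1cc(O)c2c(=O)c(OC)c(-c3cc(OCc4ccccc4)c(OC)cc3OCc3ccccc3)oc2c1 | intermediate
22 | 2-[2,5-bis(benzyloxy)-4-methoxyphenyl]-3,5,7-trimethoxy-4H-chromen-4-one | COc1cc(OC)c2c(=O)c(OC)c(-c3cc(OCc4ccccc4)c(OC)cc3OCc3ccccc3)oc2c1 | intermediate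
23 | 5-O-methyloxyayanin-A (2-(2,5-dihydroxy-4-methoxyphenyl)-3,5,7-trimethoxy-4H-chromen-4-one) | COc1cc(OC)c2c(=O)c(OC)c(-c3cc(O)c(OC)cc3O)oc2c1 | target

**Step count**

- Total step count: 12.
- Longest linear sequence: 9 steps (1, 2, 3, 6, 7, 8, 10, 11, 12, from methoxyhydroquinone 1).
- The kojic acid branch reaches the target in 8 steps and the methoxyacetylene branch in 4.

**Steps most likely to fail**

**Step 10.**
- What may go wrong: the ketene may be lost to dimerisation or to adventitious water before the volatile ynol ether captures it. The cascade may stall at the four-membered ring. Stray absorption by the pyranone or flavone chromophore may start a photorearrangement.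
- The fallback sets out from 3 and comes back at 22. It gives up the annulation of ring A and closes ring C on a bought ring A by a Baker–Venkataraman sequence.
- Bromide 3 is exchanged with n-BuLi (THF, −78 °C) to [2,5-bis(benzyloxy)-4-methoxyphenyl]lithium F1. This is quenched with CO2 and acidified to 2,5-bis(benzyloxy)-4-methoxybenzoic acid F2.
- Commercial 2-methoxy-1-(2,4,6-trihydroxyphenyl)ethanone (COCC(=O)c1c(O)cc(O)cc1O) is methylated twice (Me2SO4, 2 equiv, K2CO3, acetone). One chelated hydroxyl stays free, giving 1-(2-hydroxy-4,6-dimethoxyphenyl)-2-methoxyethanone F3.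
- Steglich esterification (EDC·HCl, DMAP, CH2Cl2) of F3 by F2 should give 3,5-dimethoxy-2-(methoxyacetyl)phenyl 2,5-bis(benzyloxy)-4-methoxybenzoate F4.
- LiHMDS (THF, −20 °C to rt) moves the aroyl group from oxygen to carbon to give 1-[2,5-bis(benzyloxy)-4-methoxyphenyl]-3-(2-hydroxy-4,6-dimethoxyphenyl)-2-methoxypropane-1,3-dione F5.
- p-TsOH in warm toluene cyclodehydrates F5 to 22, after which step 12 is run unchanged.

**Step 8.**
- What may go wrong: diazomethane may add as a 1,3-dipole across the acceptor-flanked C5=C6 bond of the pyranone. Liberated HCl may also protonate the diazoketone and displace nitrogen.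
- The fallback sets out from 10 through its chloride 11 and comes back at 12. It installs the diazo group by diazo transfer instead of by acylating diazomethane.
- Chloride 11 is coupled with MeZnCl (Pd(PPh3)4 cat., THF, 0 °C, Negishi acylation) to 6-acetyl-2-[2,5-bis(benzyloxy)-4-methoxyphenyl]-3-methoxy-4H-pyran-4-one F6.
- F6 is trifluoroacetylated (LiHMDS, then CF3CO2CH2CF3, THF, −78 °C) to 1-{6-[2,5-bis(benzyloxy)-4-methoxyphenyl]-5-methoxy-4-oxo-4H-pyran-2-yl}-4,4,4-trifluorobutane-1,3-dione F7.
- Crude F7 is treated with MsN3, Et3N and H2O in MeCN. Diazo transfer with loss of the trifluoroacetyl group (detrifluoroacetylative diazo transfer) should give 12.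

**Step 6.**
- What may go wrong: aqueous base may displace bromide from the vinylogous acyl bromide. The electron-rich ortho-alkoxy boronate may undergo protodeboronation before the slow transmetalation at the hindered centre.
- The fallback sets out from 7 and 3 and comes back at 8. It is a base-free Negishi coupling.
- Alcohol 7 is silylated (TBSCl, imidazole, DMF) to 2-bromo-6-{[(tert-butyldimethylsilyl)oxy]methyl}-3-methoxy-4H-pyran-4-one F8.
- Bromide 3 is taken through the same aryllithium F1 (n-BuLi, THF, −78 °C) and ZnCl2 to [2,5-bis(benzyloxy)-4-methoxyphenyl]zinc chloride F9.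
- Coupling of F8 and F9 (Pd(OAc)2, SPhos, THF, 40 °C) should give 2-[2,5-bis(benzyloxy)-4-methoxyphenyl]-6-{[(tert-butyldimethylsilyl)oxy]methyl}-3-methoxy-4H-pyran-4-one F10.
- TBAF buffered with AcOH (THF, 0 °C) releases 8 from F10.

**Further compounds**

F1 | step 10 | [2,5-bis(benzyloxy)-4-methoxyphenyl]lithium | [Li]c1cc(OCc2ccccc2)c(OC)cc1OCc1ccccc1
F2 | step 10 | 2,5-bis(benzyloxy)-4-methoxybenzoic acid | OC(=O)c1cc(OCc2ccccc2)c(OC)cc1OCc1ccccc1
F3 | step 10 | 1-(2-hydroxy-4,6-dimethoxyphenyl)-2-methoxyethanone | COCC(=O)c1c(O)cc(OC)cc1OC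
F4 | step 10 | 3,5-dimethoxy-2-(methoxyacetyl)phenyl 2,5-bis(benzyloxy)-4-methoxybenzoate | COCC(=O)c1c(OC)cc(OC)cc1OC(=O)c1cc(OCc2ccccc2)c(OC)cc1OCc1ccccc1
F5 | step 10 | 1-[2,5-bis(benzyloxy)-4-methoxyphenyl]-3-(2-hydroxy-4,6-dimethoxyphenyl)-2-methoxypropane-1,3-dione (racemic, enolisable) | COC(C(=O)c1c(O)cc(OC)cc1OC)C(=O)c1cc(OCc2ccccc2)c(OC)cc1OCc1ccccc1
F6 | step 8 | 6-acetyl-2-[2,5-bis(benzyloxy)-4-methoxyphenyl]-3-methoxy-4H-pyran-4-one | CC(=O)c1cc(=O)c(OC)c(-c2cc(OCc3ccccc3)c(OC)cc2OCc2ccccc2)o1
F7 | step 8 | 1-{6-[2,5-bis(benzyloxy)-4-methoxyphenyl]-5-methoxy-4-oxo-4H-pyran-2-yl}-4,4,4-trifluorobutane-1,3-dione | O=C(CC(=O)C(F)(F)F)c1cc(=O)c(OC)c(-c2cc(OCc3ccccc3)c(OC)cc2OCc2ccccc2)o1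
F8 | step 6 | 2-bromo-6-{[(tert-butyldimethylsilyl)oxy]methyl}-3-methoxy-4H-pyran-4-one | COc1c(Br)oc(CO[Si](C)(C)C(C)(C)C)cc1=O
F9 | step 6 | [2,5-bis(benzyloxy)-4-methoxyphenyl]zinc chloride | Cl[Zn]c1cc(OCc2ccccc2)c(OC)cc1OCc1ccccc1
F10 | step 6 | 2-[2,5-bis(benzyloxy)-4-methoxyphenyl]-6-{[(tert-butyldimethylsilyl)oxy]methyl}-3-methoxy-4H-pyran-4-one | COc1c(-c2cc(OCc3ccccc3)c(OC)cc2OCc2ccccc2)oc(CO[Si](C)(C)C(C)(C)C)cc1=O
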